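**Plan**

1. Retrosynthesis: the silyl ether on the 3'-oxygen is removed last. Before that the C2–C3 bond of ring C is cut, leading back to a ring-A aryl diazomethyl ketone whose O1 carries the ring-B benzyl group. Then the O1–CH2 ether bond, the C4–C3 bond (acid chloride plus diazomethane), the C4a–C4 bond (ortho-formylation) and the C8–prenyl bond (aromatic Claisen shift from O1) are cut.
2. Forward: ring A is bought as 3,5-dimethoxyphenol. The prenyl group is moved from the future O1 to C8, C4 is placed on the other ortho carbon, ring B (from isovanillin, 3'-OH as TIPS ether) is attached through O1, and ring C is closed last by making C2–C3.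
3. Feature used: C2 is α to the ring oxygen O1 and benzylic to ring B with its para-methoxy group, so its C–H bonds are hydridic. C3 is α to the C4 ketone, so it can be a keto-carbenoid. In the O1-benzyl ether the two carbons stand in a 1,6 relation.
4. Stereochemistry: C2 (S) is the only stereocenter. It is set in the ring closure itself, where a chiral dirhodium carboxylate tells apart the two enantiotopic benzylic hydrogens. The one step after it is buffered so that ring C cannot open.

Key step: step 11

Assumption: the enantiomer of Rh2(PTTL)4 is chosen so that the 2S product is formed; the first run will show the sense of induction on this substrate.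

**Route**

Step 1
Reactants: 1 3,5-dimethoxyphenol; 2 3-chloro-3-methylbut-1-yne
Product: 3 1,3-dimethoxy-5-[(2-methylbut-3-yn-2-yl)oxy]benzene
Conditions: DBU, CuCl2·2H2O (cat.), MeCN, 0 °C
Reagents that add atoms: none
Why: Copper-catalysed propargylic etherification of a phenol (ionisation of the tertiary propargylic chloride through a copper acetylide, capture by the phenoxide oxygen) should work well on this unhindered, non-chelated phenol and gives a tertiary ether that direct displacement could not.

Step 2
Reactants: 3 1,3-dimethoxy-5-[(2-methylbut-3-yn-2-yl)oxy]benzene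
Product: 4 1,3-dimethoxy-5-[(2-methylbut-3-en-2-yl)oxy]benzene
Conditions: H2 (1 atm), Pd/CaCO3 poisoned with Pb(OAc)2, quinoline, EtOAc, rt
Reagents that add atoms: none
Why: Lindlar semi-hydrogenation should stop at the terminal alkene, which the poisoned palladium surface reduces only slowly, and at room temperature the propargyl ether cannot yet cyclise to a chromene.

Step 3
Reactants: 4 1,3-dimethoxy-5-[(2-methylbut-3-en-2-yl)oxy]benzene
Product: 5 3,5-dimethoxy-2-(3-methylbut-2-en-1-yl)phenol
Conditions: N,N-diethylaniline, 130 °C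
Reagents that add atoms: none
Why: Aromatic Claisen rearrangement: the [3,3] shift joins the terminal CH2 of the 1,1-dimethylallyl group to an ortho carbon (the two ortho carbons are equivalent, the para carbon is not reached), which turns the reverse-prenyl ether into the linear prenyl group next to the phenol that becomes O1.

Step 4
Reactants: 5 3,5-dimethoxy-2-(3-methylbut-2-en-1-yl)phenol
Product: 6 2-hydroxy-4,6-dimethoxy-3-(3-methylbut-2-en-1-yl)benzaldehyde
Conditions: MgCl2, Et3N, (CH2O)n, MeCN, reflux; cold 1 M HCl work-up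
Reagents that add atoms: paraformaldehyde (reacts as formaldehyde), C=O
Why: Magnesium-mediated ortho-formylation (Casnati–Skattebøl reaction): formaldehyde is delivered inside the magnesium phenoxide to the only free ortho carbon and not to the para carbon between the two methoxy groups, and a second formaldehyde takes up hydride to give the aldehyde.

Step 5
Reactants: 7 isovanillin (3-hydroxy-4-methoxybenzaldehyde)
Product: 8 4-methoxy-3-[(triisopropylsilyl)oxy]benzaldehyde
Conditions: TIPSCl, imidazole, DMF, rt
Reagents that add atoms: chlorotri(propan-2-yl)silane (TIPSCl), CC(C)[Si](Cl)(C(C)C)C(C)C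
Why: Standard silylation of a phenol; the bulky silyl ether is needed because a free 3'-hydroxyl would be methylated by diazomethane in step 10 and would take up the carbenoid by O–H insertion in step 11, and it should survive carbonate in step 8.

Step 6
Reactants: 8 4-methoxy-3-[(triisopropylsilyl)oxy]benzaldehyde
Product: 9 {4-methoxy-3-[(triisopropylsilyl)oxy]phenyl}methanol
Conditions: NaBH4, MeOH, 0 °C
Reagents that add atoms: none
Why: Hydride reduction of an aromatic aldehyde to the benzylic alcohol, which leaves the aryl silyl ether untouched at 0 °C.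

Step 7
Reactants: 9 {4-methoxy-3-[(triisopropylsilyl)oxy]phenyl}methanol
Product: 10 [5-(bromomethyl)-2-methoxyphenoxy]tri(propan-2-yl)silane
Conditions: CBr4, PPh3, CH2Cl2, 0 °C; used at once
Reagents that add atoms: tetrabromomethane, BrC(Br)(Br)Br
Why: Appel reaction: the alcohol is activated as an alkoxyphosphonium ion and displaced by bromide under neutral conditions, so that neither the silyl ether nor the electron-rich ring is exposed to acid.

Step 8
Reactants: 6 2-hydroxy-4,6-dimethoxy-3-(3-methylbut-2-en-1-yl)benzaldehyde; 10 [5-(bromomethyl)-2-methoxyphenoxy]tri(propan-2-yl)silane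
Product: 11 2-({4-methoxy-3-[(triisopropylsilyl)oxy]phenyl}methoxy)-4,6-dimethoxy-3-(3-methylbut-2-en-1-yl)benzaldehyde
Conditions: K2CO3, n-Bu4NI (cat.), DMF, rt
Reagents that add atoms: none
Why: Williamson ether synthesis: the phenoxide of 6, though hydrogen-bonded to the aldehyde and flanked by the prenyl group, should be alkylated cleanly by the very reactive p-alkoxybenzyl bromide in DMF, as in routine benzylations of 2-hydroxyaryl aldehydes and ketones.

Step 9
Reactants: 11 2-({4-methoxy-3-[(triisopropylsilyl)oxy]phenyl}methoxy)-4,6-dimethoxy-3-(3-methylbut-2-en-1-yl)benzaldehyde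
Product: 12 2-({4-methoxy-3-[(triisopropylsilyl)oxy]phenyl}methoxy)-4,6-dimethoxy-3-(3-methylbut-2-en-1-yl)benzoic acid
Conditions: NaClO2, NaH2PO4, 2-methylbut-2-ene (large excess), t-BuOH/THF/H2O, 0 °C to rt
Reagents that add atoms: sodium chlorite, [Na+].[O-]Cl=O
Why: Pinnick (Lindgren) oxidation: chlorous acid turns the aldehyde into the acid while the large excess of 2-methylbut-2-ene takes up the hypochlorous acid that would otherwise chlorinate ring A or the prenyl group.

Step 10
Reactants: 12 2-({4-methoxy-3-[(triisopropylsilyl)oxy]phenyl}methoxy)-4,6-dimethoxy-3-(3-methylbut-2-en-1-yl)benzoic acid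
Product: 14 2-diazo-1-[2-({4-methoxy-3-[(triisopropylsilyl)oxy]phenyl}methoxy)-4,6-dimethoxy-3-(3-methylbut-2-en-1-yl)phenyl]ethan-1-one, via aroyl chloride 13 (not isolated)
Conditions: 1-chloro-N,N,2-trimethylprop-1-en-1-amine, CH2Cl2, 0 °C to rt; then CH2N2 (3 equiv), Et2O, 0 °C
Reagents that add atoms: diazomethane, C=[N+]=[N-]; 1-chloro-N,N,2-trimethylprop-1-en-1-amine, CC(C)=C(Cl)N(C)C (gives only the chlorine of 13)
Why: Acylation of diazomethane by an acid chloride (first stage of the Arndt–Eistert sequence): the α-chloroenamine makes the acid chloride under neutral conditions, without HCl that could cleave the acid-labile p-alkoxybenzyl ether, and a second equivalent of diazomethane removes the HCl set free in the acylation.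

Step 11
Reactants: 14 2-diazo-1-[2-({4-methoxy-3-[(triisopropylsilyl)oxy]phenyl}methoxy)-4,6-dimethoxy-3-(3-methylbut-2-en-1-yl)phenyl]ethan-1-one
Product: 15 (2S)-5,7-dimethoxy-2-{4-methoxy-3-[(triisopropylsilyl)oxy]phenyl}-8-(3-methylbut-2-en-1-yl)-2,3-dihydro-4H-chromen-4-one
Conditions: Rh2(PTTL)4 (dirhodium tetrakis[N-phthaloyl-tert-leucinate], 1 mol%, using the enantiomer that gives 15), CH2Cl2, 4 Å molecular sieves, 0 °C, slow addition of 14
Reagents that add atoms: none
Why: Loss of N2 from 14 at the dirhodium core gives an electrophilic keto-carbenoid at the future C3, which inserts in a concerted, hydride-transfer-like three-centre transition state into one of the two enantiotopic C–H bonds of the O1–CH2–aryl group, so that the C2–C3 bond and the second C3–H bond form together. The closest known reaction type is the intramolecular C–H insertion of o-alkoxyaryl α-diazoketones under chiral divalent rhodium carboxylates, which gives 2-substituted chroman-4-ones. Ring C is the only ring closed, as a six-membered ring by 1,6-insertion through a chair-like arrangement of C3, C4, C4a, C8a, O1 and C2 with ring B pseudo-equatorial. C2 is the only new stereocenter and is set by the catalyst, whose pocket of four N-phthaloyl-tert-leucinate ligands admits the carbenoid to one benzylic hydrogen only, while the neutral medium offers no path to the ring-opened chalcone that would racemise it. The step needs site selectivity for the O1–CH2 group over the C–H bonds of the C5 methoxy group, over oxonium ylide formation at O1 and over the prenyl alkene. The C2–H bond is the most hydridic one in reach (α to oxygen and benzylic to a para-methoxyaryl ring, against a primary non-benzylic methoxy C–H), carboxylate-bridged rhodium favours insertion over ylide chemistry, and the prenyl group sits meta to the acyl carbon so that no strain-free ring can link it to the carbenoid.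

Step 12
Reactants: 15 (2S)-5,7-dimethoxy-2-{4-methoxy-3-[(triisopropylsilyl)oxy]phenyl}-8-(3-methylbut-2-en-1-yl)-2,3-dihydro-4H-chromen-4-one
Product: 16 (2S)-2-(3-hydroxy-4-methoxyphenyl)-5,7-dimethoxy-8-(3-methylbut-2-en-1-yl)-2,3-dihydro-4H-chromen-4-one
Conditions: TBAF, AcOH (1:1), THF, 0 °C
Reagents that add atoms: none
Why: Fluoride-mediated cleavage of an aryl silyl ether: the strong Si–F bond drives the reaction, and acetic acid keeps the medium near neutral so that the flavanone is not opened to the chalcone by retro-oxa-Michael reaction and C2 keeps its configuration.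

**Compound list**

1 | 3,5-dimethoxyphenol | COc1cc(O)cc(OC)c1 | starting material
2 | 3-chloro-3-methylbut-1-yne | CC(C)(Cl)C#C | starting material
3 | 1,3-dimethoxy-5-[(2-methylbut-3-yn-2-yl)oxy]benzene | COc1cc(OC)cc(OC(C)(C)C#C)c1 | intermediate
4 | 1,3-dimethoxy-5-[(2-methylbut-3-en-2-yl)oxy]benzene | COc1cc(OC)cc(OC(C)(C)C=C)c1 | intermediate
5 | 3,5-dimethoxy-2-(3-methylbut-2-en-1-yl)phenol | COc1cc(O)c(CC=C(C)C)c(OC)c1 | intermediate
6 | 2-hydroxy-4,6-dimethoxy-3-(3-methylbut-2-en-1-yl)benzaldehyde | COc1cc(OC)c(C=O)c(O)c1CC=C(C)C | intermediate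
7 | isovanillin (3-hydroxy-4-methoxybenzaldehyde) | COc1ccc(C=O)cc1O | starting material
8 | 4-methoxy-3-[(triisopropylsilyl)oxy]benzaldehyde | COc1ccc(C=O)cc1O[Si](C(C)C)(C(C)C)C(C)C | intermediate
9 | {4-methoxy-3-[(triisopropylsilyl)oxy]phenyl}methanol | COc1ccc(CO)cc1O[Si](C(C)C)(C(C)C)C(C)C | intermediate
10 | [5-(bromomethyl)-2-methoxyphenoxy]tri(propan-2-yl)silane | COc1ccc(CBr)cc1O[Si](C(C)C)(C(C)C)C(C)C | intermediate
11 | 2-({4-methoxy-3-[(triisopropylsilyl)oxy]phenyl}methoxy)-4,6-dimethoxy-3-(3-methylbut-2-en-1-yl)benzaldehyde | COc1ccc(COc2c(CC=C(C)C)c(OC)cc(OC)c2C=O)cc1O[Si](C(C)C)(C(C)C)C(C)C | intermediate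
12 | 2-({4-methoxy-3-[(triisopropylsilyl)oxy]phenyl}methoxy)-4,6-dimethoxy-3-(3-methylbut-2-en-1-yl)benzoic acid | COc1ccc(COc2c(CC=C(C)C)c(OC)cc(OC)c2C(=O)O)cc1O[Si](C(C)C)(C(C)C)C(C)C | intermediate
13 | 2-({4-methoxy-3-[(triisopropylsilyl)oxy]phenyl}methoxy)-4,6-dimethoxy-3-(3-methylbut-2-en-1-yl)benzoyl chloride | COc1ccc(COc2c(CC=C(C)C)c(OC)cc(OC)c2C(=O)Cl)cc1O[Si](C(C)C)(C(C)C)C(C)C | intermediate
14 | 2-diazo-1-[2-({4-methoxy-3-[(triisopropylsilyl)oxy]phenyl}methoxy)-4,6-dimethoxy-3-(3-methylbut-2-en-1-yl)phenyl]ethan-1-one | COc1ccc(COc2c(CC=C(C)C)c(OC)cc(OC)c2C(=O)C=[N+]=[N-])cc1O[Si](C(C)C)(C(C)C)C(C)C | intermediate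
15 | (2S)-5,7-dimethoxy-2-{4-methoxy-3-[(triisopropylsilyl)oxy]phenyl}-8-(3-methylbut-2-en-1-yl)-2,3-dihydro-4H-chromen-4-one | COc1ccc([C@@H]2CC(=O)c3c(OC)cc(OC)c(CC=C(C)C)c3O2)cc1O[Si](C(C)C)(C(C)C)C(C)C | intermediate
16 | (2S)-2-(3-hydroxy-4-methoxyphenyl)-5,7-dimethoxy-8-(3-methylbut-2-en-1-yl)-2,3-dihydro-4H-chromen-4-one | COc1ccc([C@@H]2CC(=O)c3c(OC)cc(OC)c(CC=C(C)C)c3O2)cc1O | target

**Step count**

Total step count: 12. Longest linear sequence: 9 steps (steps 1 to 4 and 8 to 12).

**Steps most likely to fail**

Step 11. What may go wrong: capture of the carbenoid by the lone pair of O1 to give an oxonium ylide that undergoes 1,2-benzyl shift, insertion into the neighbouring methoxy group, or poor discrimination between the two benzylic hydrogens. The fallback sets out from 6 and comes back at 16. Compound 6 is treated with HC≡CMgBr (2.5 equiv, THF, −20 °C) to give the propargylic alcohol 1-[2-hydroxy-4,6-dimethoxy-3-(3-methylbut-2-en-1-yl)phenyl]prop-2-yn-1-ol F1. MnO2 in CH2Cl2 oxidises it to the ynone 1-[2-hydroxy-4,6-dimethoxy-3-(3-methylbut-2-en-1-yl)phenyl]prop-2-yn-1-one F2, which on addition of Et2NH in EtOH should close by 6-endo-dig oxa-Michael addition to the chromone 5,7-dimethoxy-8-(3-methylbut-2-en-1-yl)-4H-chromen-4-one F3. Asymmetric conjugate addition of commercial (3-hydroxy-4-methoxyphenyl)boronic acid to F3 should then give 16 directly, so that steps 5 to 12 are not needed. The conditions are Pd(OCOCF3)2, the enantiomer of the pyridine–oxazoline ligand t-BuPyOx that leads to the 2S series, NH4PF6 and water in 1,2-dichloroethane at 60 °C; this conjugate arylation of chromones by divalent palladium is a known route to flavanones.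

Step 10. What may go wrong: loss of the acid-labile p-alkoxybenzyl ether during activation of the acid, or slow acylation of diazomethane at the doubly ortho-substituted acid chloride, so that side reactions of the acid chloride take over. The fallback sets out from 11 and comes back at 14; it also by-passes step 9 and its risk of ring chlorination. MeMgBr (THF, 0 °C) adds to 11 to give the racemic carbinol 1-[2-({4-methoxy-3-[(triisopropylsilyl)oxy]phenyl}methoxy)-4,6-dimethoxy-3-(3-methylbut-2-en-1-yl)phenyl]ethan-1-ol F4. Dess–Martin periodinane (NaHCO3, CH2Cl2) gives the methyl ketone 1-[2-({4-methoxy-3-[(triisopropylsilyl)oxy]phenyl}methoxy)-4,6-dimethoxy-3-(3-methylbut-2-en-1-yl)phenyl]ethan-1-one F5. Detrifluoroacetylative diazo transfer (Regitz type) then follows: LiN(SiMe3)2 in THF at −78 °C and CF3CO2CH2CF3 give the diketone 4,4,4-trifluoro-1-[2-({4-methoxy-3-[(triisopropylsilyl)oxy]phenyl}methoxy)-4,6-dimethoxy-3-(3-methylbut-2-en-1-yl)phenyl]butane-1,3-dione F6, which is not isolated, and MsN3, Et3N and H2O in MeCN at rt should give 14.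

Step 3. What may go wrong: ionisation of the tertiary allyl aryl ether instead of the concerted shift (loss of the five-carbon unit as isoprene, or recombination at the para carbon between the methoxy groups), or acid-catalysed closure of the o-prenylphenol to a 2,2-dimethylchroman. The fallback sets out from 1 and comes back at 5; steps 1 and 2 are then not needed. Compound 1 is allylated (allyl bromide, K2CO3, acetone, reflux) to 1,3-dimethoxy-5-(prop-2-en-1-yloxy)benzene F7. Claisen rearrangement (N,N-diethylaniline, 200 °C) gives 3,5-dimethoxy-2-(prop-2-en-1-yl)phenol F8. Cross-metathesis with excess 2-methylbut-2-ene and the second-generation Grubbs catalyst RuCl2(=CHPh)(PCy3)(H2IMes) (CH2Cl2, 40 °C) should give 5.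

**Further compounds**

F1 | step 11 | 1-[2-hydroxy-4,6-dimethoxy-3-(3-methylbut-2-en-1-yl)phenyl]prop-2-yn-1-ol (racemic) | COc1cc(OC)c(C(O)C#C)c(O)c1CC=C(C)C
F2 | step 11 | 1-[2-hydroxy-4,6-dimethoxy-3-(3-methylbut-2-en-1-yl)phenyl]prop-2-yn-1-one | COc1cc(OC)c(C(=O)C#C)c(O)c1CC=C(C)C
F3 | step 11 | 5,7-dimethoxy-8-(3-methylbut-2-en-1-yl)-4H-chromen-4-one | COc1cc(OC)c2c(=O)ccoc2c1CC=C(C)C
F4 | step 10 | 1-[2-({4-methoxy-3-[(triisopropylsilyl)oxy]phenyl}methoxy)-4,6-dimethoxy-3-(3-methylbut-2-en-1-yl)phenyl]ethan-1-ol (racemic) | COc1ccc(COc2c(CC=C(C)C)c(OC)cc(OC)c2C(C)O)cc1O[Si](C(C)C)(C(C)C)C(C)C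
F5 | step 10 | 1-[2-({4-methoxy-3-[(triisopropylsilyl)oxy]phenyl}methoxy)-4,6-dimethoxy-3-(3-methylbut-2-en-1-yl)phenyl]ethan-1-one | COc1ccc(COc2c(CC=C(C)C)c(OC)cc(OC)c2C(C)=O)cc1O[Si](C(C)C)(C(C)C)C(C)C
F6 | step 10 | 4,4,4-trifluoro-1-[2-({4-methoxy-3-[(triisopropylsilyl)oxy]phenyl}methoxy)-4,6-dimethoxy-3-(3-methylbut-2-en-1-yl)phenyl]butane-1,3-dione | COc1ccc(COc2c(CC=C(C)C)c(OC)cc(OC)c2C(=O)CC(=O)C(F)(F)F)cc1O[Si](C(C)C)(C(C)C)C(C)C
F7 | step 3 | 1,3-dimethoxy-5-(prop-2-en-1-yloxy)benzene | C=CCOc1cc(OC)cc(OC)c1
F8 | step 3 | 3,5-dimethoxy-2-(prop-2-en-1-yl)phenol | C=CCc1c(O)cc(OC)cc1OC
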